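**Retrosynthetic overview** (target numbering: ring C1 side chain, C2 OAng, C3 OH, C4 C(CH3)OH, C5 C=O, C6 OAng; chain C7 =CH2, C8 OAng, C9, C10/C11 oxirane)
1. Late disconnections: C3–O silyl ether, C10–C11 oxirane (Shi), the three angelates (mixed anhydride), C10=C11 (cross-metathesis), C8–C9 (Brown allylation), C7=CH2 (Eschenmoser), C4–OH (enolate oxidation); all lead back to allyl cyclohexanone 18.
2. The strategy rests on the C5 ketone carrying a β-hydroxyl at C3 and oxygens at C2 and C6 that are both trans to the C1 branch. This is the pattern a Ferrier carbocyclization leaves, so the C3–C4 bond is cut to give pyranoside 15; its C1–C5 become ring C3, C2, C1, C6, C5 and its exocyclic ethylidene carbon becomes C4 with the methyl group.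
3. 15 comes from methyl α-D-mannopyranoside: 3,4-anhydro-talo epoxide, copper-catalysed allyl opening at sugar C3 (ido pattern), PMB ethers, C6 aldehyde, enol triflate, Negishi methylation.
4. Ring order: the cyclohexanone is the only carbocycle and is closed in step 12; the oxirane is closed in step 21.

Key step: step 12

Abbreviations: PMB = 4-methoxybenzyl, TBDPS = tert-butyldiphenylsilyl, TES = triethylsilyl, Ang = angeloyl ((Z)-2-methylbut-2-enoyl), Ipc = isopinocampheyl. In carbocycle names, β is the ring face of the C1 substituent and α the opposite face.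

Assumption: step 12 is taken to give the 4α-methyl epimer of 18 and steps 10–11 the (Z)-alkenes; the other isomers would converge, because sugar C6 and ring C4 both pass through trigonal intermediates (steps 12 and 14).

**Step 1**
Reactants: 1 methyl α-D-mannopyranoside
Product: 3 methyl 2,3-O-isopropylidene-α-D-mannopyranoside, via diacetonide 2 (not isolated)
Conditions: Me2C(OMe)2, TsOH·H2O (cat.), acetone, rt; then H2O, rt; Et3N
Reagents that add atoms: 2,2-dimethoxypropane, COC(C)(C)OC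
Why: Acid-catalysed acetal exchange gives the bis-acetonide, and graded hydrolysis removes the six-membered 4,6-acetal faster than the cis-fused 2,3-dioxolane (acetal protection and selective deprotection).

**Step 2**
Reactants: 3 methyl 2,3-O-isopropylidene-α-D-mannopyranoside
Product: 4 methyl 6-O-TBDPS-2,3-O-isopropylidene-α-D-mannopyranoside
Conditions: TBDPSCl, imidazole, DMF, 0 °C
Reagents that add atoms: tert-butyl(chloro)diphenylsilane, CC(C)(C)[Si](Cl)(c1ccccc1)c1ccccc1
Why: The bulky silyl chloride reacts with the primary C6 hydroxyl much faster than with the secondary C4 hydroxyl (selective silylation).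

**Step 3**
Reactants: 4 methyl 6-O-TBDPS-2,3-O-isopropylidene-α-D-mannopyranoside
Product: 5 methyl 6-O-TBDPS-2,3-O-isopropylidene-4-O-methanesulfonyl-α-D-mannopyranoside
Conditions: MsCl, Et3N, CH2Cl2, 0 °C
Reagents that add atoms: methanesulfonyl chloride, CS(=O)(=O)Cl
Why: Sulfonylation of the only free hydroxyl turns O4 into a leaving group without touching the C4 configuration.

**Step 4**
Reactants: 5 methyl 6-O-TBDPS-2,3-O-isopropylidene-4-O-methanesulfonyl-α-D-mannopyranoside
Product: 6 methyl 6-O-TBDPS-4-O-methanesulfonyl-α-D-mannopyranoside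
Conditions: 80% aq. AcOH, 60 °C
Reagents that add atoms: none
Why: Acetal hydrolysis frees the 2,3-diol, while the methyl glycoside, the mesylate and the acid-stable TBDPS ether are expected to survive.

**Step 5**
Reactants: 6 methyl 6-O-TBDPS-4-O-methanesulfonyl-α-D-mannopyranoside
Product: 7 methyl 3,4-anhydro-6-O-TBDPS-α-D-talopyranoside
Conditions: NaOMe, MeOH/CH2Cl2, 0 °C to rt
Reagents that add atoms: none
Why: Intramolecular Williamson (SN2) closure: the O3 alkoxide displaces the trans C4 mesylate with inversion at C4, and the cis O2 cannot attack C3, so the epoxide does not migrate.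

**Step 6**
Reactants: 7 methyl 3,4-anhydro-6-O-TBDPS-α-D-talopyranoside; 8 allylmagnesium bromide
Product: 9 methyl 3-C-allyl-3-deoxy-6-O-TBDPS-α-D-idopyranoside
Conditions: 8 (4 equiv), CuI (10 mol %), THF, −40 to 0 °C; aq. NH4Cl
Reagents that add atoms: allylmagnesium bromide (8), C=CC[Mg]Br
Why: Copper-catalysed Grignard opening of the epoxide follows the Fürst–Plattner rule: trans-diaxial attack at C3 anti to the epoxide oxygen inverts C3 and leaves O4 in the talo sense, giving the ido pattern at C2–C4.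

**Step 7**
Reactants: 9 methyl 3-C-allyl-3-deoxy-6-O-TBDPS-α-D-idopyranoside
Product: 10 methyl 3-C-allyl-3-deoxy-2,4-di-O-PMB-6-O-TBDPS-α-D-idopyranoside
Conditions: NaH, PMBCl, Bu4NI (cat.), DMF, 0 °C to rt
Reagents that add atoms: 4-methoxybenzyl chloride, COc1ccc(CCl)cc1
Why: Williamson etherification of both secondary alkoxides with the reactive benzylic halide (iodide catalysis); no stereocentre is involved.

**Step 8**
Reactants: 10 methyl 3-C-allyl-3-deoxy-2,4-di-O-PMB-6-O-TBDPS-α-D-idopyranoside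
Product: 11 methyl 3-C-allyl-3-deoxy-2,4-di-O-PMB-α-D-idopyranoside
Conditions: Bu4NF, THF, rt; aq. NH4Cl
Reagents that add atoms: none
Why: Fluoride cleaves the Si–O bond and frees the primary C6 hydroxyl; ethers, acetal and alkene are inert.

**Step 9**
Reactants: 11 methyl 3-C-allyl-3-deoxy-2,4-di-O-PMB-α-D-idopyranoside
Product: 12 methyl 3-C-allyl-3-deoxy-2,4-di-O-PMB-α-D-ido-hexodialdo-1,5-pyranoside
Conditions: Dess–Martin periodinane, NaHCO3, CH2Cl2, 0 °C to rt
Reagents that add atoms: none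
Why: Dess–Martin oxidation gives the C6 aldehyde under buffered, non-basic conditions that should not epimerise C5 or eliminate the C4 ether.

**Step 10**
Reactants: 12 methyl 3-C-allyl-3-deoxy-2,4-di-O-PMB-α-D-ido-hexodialdo-1,5-pyranoside
Product: 14 methyl (Z)-3-C-allyl-3-deoxy-2,4-di-O-PMB-6-O-(trifluoromethanesulfonyl)hex-5-enopyranoside (α-glycoside; C2–C4 as in 11), via potassium enolate 13 (not isolated)
Conditions: PhNTf2, KN(SiMe3)2, THF, −78 °C (base added last)
Reagents that add atoms: N-phenylbis(trifluoromethanesulfonimide), FC(F)(F)S(=O)(=O)N(c1ccccc1)S(=O)(=O)C(F)(F)F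
Why: The aldehyde has a single α-hydrogen (H5), so enolate O-sulfonylation can place the double bond only at C5=C6; trapping in situ at −78 °C should outrun loss of the poor C4 alkoxide leaving group (enol triflate formation).

**Step 11**
Reactants: 14 enol triflate
Product: 15 methyl (Z)-3-C-allyl-3,6,7-trideoxy-2,4-di-O-PMB-hept-5-enopyranoside (α-glycoside; C2–C4 as in 11)
Conditions: MeZnCl, Pd(PPh3)4 (5 mol %), THF, rt to 45 °C
Reagents that add atoms: methylzinc chloride, C[Zn]Cl
Why: Negishi coupling: zerovalent palladium inserts into the alkenyl C–O triflate bond and the methyl group is transferred with retention, giving the exocyclic ethylidene enol ether with the double bond fixed at C5=C6.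

**Step 12**
Reactants: 15 methyl (Z)-3-C-allyl-3,6,7-trideoxy-2,4-di-O-PMB-hept-5-enopyranoside
Product: 18 1β-allyl-3α-hydroxy-4α-methyl-2α,6α-bis(PMB-oxy)cyclohexan-5-one, via mercurated hemiketal 16 (not isolated), via mercurio keto aldehyde 17 (not isolated)
Conditions: Hg(OCOCF3)2 (10 mol %), acetone/H2O (2:1), rt
Reagents that add atoms: water, O
Why: Divalent mercury adds to the electron-rich C5=C6 enol ether with water at C5, hemiketal 16 collapses to the C5 ketone, and the freed anomeric hemiacetal loses methanol to give 1,5-keto aldehyde 17 with mercury α to the ketone. This α-mercurio ketone reacts as a mercury enolate with the aldehyde, forming the ring C3–C4 bond and releasing the mercury salt for the next turnover; the closest known reaction type is the Ferrier carbocyclization of hex-5-enopyranosides, including 6-substituted ones under catalytic Hg(OCOCF3)2. The cyclohexanone closes in a 6-(enolexo)-exo-trig aldol mode. The C3 carbinol is set by a chair transition state in which the sugar-derived C2, C1 and C6 substituents are all equatorial and the aldehyde oxygen lies axial toward the mercury-bound enolate oxygen, which places the new hydroxyl cis to the C2 ether and trans to the C1 allyl group; the C4 methyl centre should settle equatorial but is immaterial because C4 becomes trigonal again in step 14. The step needs chemoselectivity for the enol ether over the allyl alkene and the anisyl rings, secured by the much higher nucleophilicity of the enol ether toward a catalytic amount of mercury salt, and it needs the β-hydroxy ketone to survive, secured by neutral aqueous acetone at room temperature.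

**Step 13**
Reactants: 18 1β-allyl-3α-hydroxy-4α-methyl-2α,6α-bis(PMB-oxy)cyclohexan-5-one
Product: 19 1β-allyl-4α-methyl-2α,6α-bis(PMB-oxy)-3α-(TES-oxy)cyclohexan-5-one
Conditions: Et3SiOTf, 2,6-lutidine, CH2Cl2, −78 °C
Reagents that add atoms: triethylsilyl trifluoromethanesulfonate, CC[Si](CC)(CC)OS(=O)(=O)C(F)(F)F
Why: Silylation with a silyl triflate and a hindered weak base caps the axial C3 hydroxyl at low temperature without triggering β-elimination to the enone.

**Step 14**
Reactants: 19 1β-allyl-4α-methyl-2α,6α-bis(PMB-oxy)-3α-(TES-oxy)cyclohexan-5-one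
Product: 21 1β-allyl-4β-hydroxy-4α-methyl-2α,6α-bis(PMB-oxy)-3α-(TES-oxy)cyclohexan-5-one, via sodium enolate 20 (not isolated)
Conditions: NaN(SiMe3)2, THF, −78 °C; then 2-(phenylsulfonyl)-3-phenyloxaziridine, −78 °C; aq. NH4Cl at −78 °C
Reagents that add atoms: 2-(phenylsulfonyl)-3-phenyloxaziridine, O=S(=O)(c1ccccc1)N1OC1c1ccccc1
Why: Kinetic deprotonation is expected at C4 and not at the C6 hydrogen geminal to the PMB ether (α-alkoxy ketones usually enolise on the non-oxygenated side), and Davis oxidation of the enolate delivers oxygen anti to the axial C3 silyloxy group, setting the C4 carbinol β (trans to O3).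

**Step 15**
Reactants: 21 1β-allyl-4β-hydroxy-4α-methyl-2α,6α-bis(PMB-oxy)-3α-(TES-oxy)cyclohexan-5-one
Product: 23 4β-hydroxy-4α-methyl-1β-(2-oxoethyl)-2α,6α-bis(PMB-oxy)-3α-(TES-oxy)cyclohexan-5-one, via diol 22 (not isolated)
Conditions: OsO4 (2 mol %), NMO, acetone/H2O, rt; then NaIO4, 0 °C, short contact
Reagents that add atoms: N-methylmorpholine N-oxide (oxygen source for the OsO4 cycle), C[N+]1([O-])CCOCC1
Why: Dihydroxylation of the only alkene followed by periodate glycol cleavage gives the aldehyde without ozone (which would attack the PMB rings), and the vicinal diol is cleaved much faster than the hindered tertiary α-ketol.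

**Step 16**
Reactants: 23 4β-hydroxy-4α-methyl-1β-(2-oxoethyl)-2α,6α-bis(PMB-oxy)-3α-(TES-oxy)cyclohexan-5-one
Product: 25 1β-(3-oxoprop-1-en-2-yl)-4β-hydroxy-4α-methyl-2α,6α-bis(PMB-oxy)-3α-(TES-oxy)cyclohexan-5-one, via Mannich base 24 (not isolated)
Conditions: CH2=NMe2+ I− (Eschenmoser's salt), Et3N, CH2Cl2, rt
Reagents that add atoms: N,N-dimethylmethyleneiminium iodide, C=[N+](C)C.[I-]
Why: Mannich reaction at the aldehyde α-methylene followed by loss of dimethylamine gives the 2-substituted acrolein (Eschenmoser methylenation); the hindered ketone α-methine at C6 does not compete.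

**Step 17**
Reactants: 25 1β-(3-oxoprop-1-en-2-yl)-4β-hydroxy-4α-methyl-2α,6α-bis(PMB-oxy)-3α-(TES-oxy)cyclohexan-5-one; 8 allylmagnesium bromide
Product: 27 4β-hydroxy-1β-[(3S)-3-hydroxyhexa-1,5-dien-2-yl]-4α-methyl-2α,6α-bis(PMB-oxy)-3α-(TES-oxy)cyclohexan-5-one, via borinate 26 (not isolated)
Conditions: (−)-Ipc2BOMe (from (+)-α-pinene), 8, Et2O, 0 °C to rt; then 25, −78 °C; then HOCH2CH2NH2, rt
Reagents that add atoms: allylmagnesium bromide (8), delivered as the B-allyl borane, C=CC[Mg]Br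
Why: Reagent-controlled Brown allylboration through a chair six-membered transition state adds allyl to the aldehyde face that gives the (8S) carbinol, while the hindered C5 ketone and the tertiary hydroxyl do not react at −78 °C and the non-oxidative work-up spares the α-ketol.

**Step 18**
Reactants: 27 homoallylic alcohol; 28 2-methylbut-2-ene
Product: 29 4β-hydroxy-1β-[(3S)-3-hydroxy-6-methylhepta-1,5-dien-2-yl]-4α-methyl-2α,6α-bis(PMB-oxy)-3α-(TES-oxy)cyclohexan-5-one
Conditions: RuCl2(=CHPh)(H2IMes)(PCy3) (second-generation Grubbs catalyst, 5 mol %), 28 (large excess), CH2Cl2, 35 °C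
Reagents that add atoms: 2-methylbut-2-ene (28), CC=C(C)C
Why: Olefin cross-metathesis of the monosubstituted alkene with 2-methylbut-2-ene installs the isopropylidene terminus, and the hindered 1,1-disubstituted C7 methylene does not engage the ruthenium carbene.

**Step 19**
Reactants: 29 4β-hydroxy-1β-[(3S)-3-hydroxy-6-methylhepta-1,5-dien-2-yl]-4α-methyl-2α,6α-bis(PMB-oxy)-3α-(TES-oxy)cyclohexan-5-one
Product: 30 2α,4β,6α-trihydroxy-1β-[(3S)-3-hydroxy-6-methylhepta-1,5-dien-2-yl]-4α-methyl-3α-(TES-oxy)cyclohexan-5-one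
Conditions: DDQ, CH2Cl2/pH 7 phosphate buffer, 0 °C
Reagents that add atoms: none
Why: Oxidative PMB cleavage by electron transfer to DDQ and hydrolysis of the benzylic oxocarbenium ions frees O2 and O6, while the buffered medium protects the silyl ether and the alkenes.

**Step 20**
Reactants: 30 triol; 31 angelic acid
Product: 32 2α,6α-bis(angeloyloxy)-1β-[(3S)-3-(angeloyloxy)-6-methylhepta-1,5-dien-2-yl]-4β-hydroxy-4α-methyl-3α-(TES-oxy)cyclohexan-5-one
Conditions: 31, 2,4,6-trichlorobenzoyl chloride, Et3N, toluene, rt; then 30, toluene, 80 °C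
Reagents that add atoms: angelic acid (31), C/C=C(/C)C(=O)O
Why: Yamaguchi-type acylation through the preformed mixed anhydride, run without a nucleophilic catalyst, is the protocol that should keep the (Z) geometry; the tertiary C4 hydroxyl and the silylated O3 are not acylated.

**Step 21**
Reactants: 32 tris-angelate
Product: 33 2α,6α-bis(angeloyloxy)-1β-{(3S)-3-(angeloyloxy)-4-[(2R)-3,3-dimethyloxiran-2-yl]but-1-en-2-yl}-4β-hydroxy-4α-methyl-3α-(TES-oxy)cyclohexan-5-one
Conditions: D-fructose-derived Shi ketone (30 mol %), KHSO5 (Oxone), K2CO3, Bu4NHSO4, MeCN/CH2(OMe)2/aq. Na2B4O7 buffer, 0 °C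
Reagents that add atoms: potassium peroxymonosulfate, [K+].[O-]S(=O)(=O)OO
Why: Shi epoxidation: the chiral dioxirane attacks the most electron-rich, trisubstituted C10=C11 alkene through the spiro transition state that gives the (10R) oxirane, while the hindered C7 methylene and the electron-poor angelates do not react.

**Step 22**
Reactants: 33 silyl-protected epoxide
Product: 34 CNP0313777.1 (target)
Conditions: Bu4NF, AcOH (1:1), THF, 0 °C to rt
Reagents that add atoms: none
Why: Fluoride cleaves the Si–O bond, and the acetic acid buffer keeps the medium near neutral so that the oxirane stays closed and the C2 angelate does not migrate to O3.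

**Compound list**
1 | methyl α-D-mannopyranoside | CO[C@@H]1[C@@H](O)[C@@H](O)[C@H](O)[C@@H](CO)O1 | starting material
2 | methyl 2,3:4,6-di-O-isopropylidene-α-D-mannopyranoside (not isolated) | CO[C@@H]1[C@@H](OC2(C)C)[C@@H](O2)[C@H](OC3(C)C)[C@@H](CO3)O1 | intermediate
3 | methyl 2,3-O-isopropylidene-α-D-mannopyranoside | CO[C@@H]1[C@@H](OC2(C)C)[C@@H](O2)[C@H](O)[C@@H](CO)O1 | intermediate
4 | methyl 6-O-TBDPS-2,3-O-isopropylidene-α-D-mannopyranoside | CO[C@@H]1[C@@H](OC2(C)C)[C@@H](O2)[C@H](O)[C@@H](CO[Si](c2ccccc2)(c2ccccc2)C(C)(C)C)O1 | intermediate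
5 | methyl 6-O-TBDPS-2,3-O-isopropylidene-4-O-methanesulfonyl-α-D-mannopyranoside | CO[C@@H]1[C@@H](OC2(C)C)[C@@H](O2)[C@H](OS(C)(=O)=O)[C@@H](CO[Si](c2ccccc2)(c2ccccc2)C(C)(C)C)O1 | intermediate
6 | methyl 6-O-TBDPS-4-O-methanesulfonyl-α-D-mannopyranoside | CO[C@@H]1[C@@H](O)[C@@H](O)[C@H](OS(C)(=O)=O)[C@@H](CO[Si](c2ccccc2)(c2ccccc2)C(C)(C)C)O1 | intermediate
7 | methyl 3,4-anhydro-6-O-TBDPS-α-D-talopyranoside | CO[C@@H]1[C@@H](O)[C@H]2O[C@H]2[C@@H](CO[Si](c2ccccc2)(c2ccccc2)C(C)(C)C)O1 | intermediate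
8 | allylmagnesium bromide | C=CC[Mg]Br | starting material
9 | methyl 3-C-allyl-3-deoxy-6-O-TBDPS-α-D-idopyranoside | CO[C@@H]1[C@@H](O)[C@H](CC=C)[C@@H](O)[C@@H](CO[Si](c2ccccc2)(c2ccccc2)C(C)(C)C)O1 | intermediate
10 | methyl 3-C-allyl-3-deoxy-2,4-di-O-PMB-6-O-TBDPS-α-D-idopyranoside | CO[C@@H]1[C@@H](OCc2ccc(OC)cc2)[C@H](CC=C)[C@@H](OCc2ccc(OC)cc2)[C@@H](CO[Si](c2ccccc2)(c2ccccc2)C(C)(C)C)O1 | intermediate
11 | methyl 3-C-allyl-3-deoxy-2,4-di-O-PMB-α-D-idopyranoside | CO[C@@H]1[C@@H](OCc2ccc(OC)cc2)[C@H](CC=C)[C@@H](OCc2ccc(OC)cc2)[C@@H](CO)O1 | intermediate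
12 | methyl 3-C-allyl-3-deoxy-2,4-di-O-PMB-α-D-ido-hexodialdo-1,5-pyranoside | CO[C@@H]1[C@@H](OCc2ccc(OC)cc2)[C@H](CC=C)[C@@H](OCc2ccc(OC)cc2)[C@@H](C=O)O1 | intermediate
13 | potassium (Z)-enolate of 12 (not isolated) | CO[C@@H]1[C@@H](OCc2ccc(OC)cc2)[C@H](CC=C)[C@@H](OCc2ccc(OC)cc2)/C(=C/[O-])O1.[K+] | intermediate
14 | methyl (Z)-3-C-allyl-3-deoxy-2,4-di-O-PMB-6-O-triflyl-hex-5-enopyranoside | CO[C@@H]1[C@@H](OCc2ccc(OC)cc2)[C@H](CC=C)[C@@H](OCc2ccc(OC)cc2)/C(=C/OS(=O)(=O)C(F)(F)F)O1 | intermediate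
15 | methyl (Z)-3-C-allyl-3,6,7-trideoxy-2,4-di-O-PMB-hept-5-enopyranoside | CO[C@@H]1[C@@H](OCc2ccc(OC)cc2)[C@H](CC=C)[C@@H](OCc2ccc(OC)cc2)/C(=C/C)O1 | intermediate
16 | C5 hemiketal with (trifluoroacetoxy)mercury on C6 (not isolated; C5, C6 mixtures) | CO[C@@H]1[C@@H](OCc2ccc(OC)cc2)[C@H](CC=C)[C@@H](OCc2ccc(OC)cc2)C(O)(C(C)[Hg]OC(=O)C(F)(F)F)O1 | intermediate
17 | 3-allyl-2,4-bis(PMB-oxy)-5-oxo-6-[(trifluoroacetoxy)mercurio]heptanal (not isolated) | O=C[C@@H](OCc1ccc(OC)cc1)[C@H](CC=C)[C@@H](OCc1ccc(OC)cc1)C(=O)C(C)[Hg]OC(=O)C(F)(F)F | intermediate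
18 | 1β-allyl-3α-hydroxy-4α-methyl-2α,6α-bis(PMB-oxy)cyclohexan-5-one | C=CC[C@H]1[C@H](OCc2ccc(OC)cc2)[C@H](O)[C@H](C)C(=O)[C@@H]1OCc2ccc(OC)cc2 | intermediate
19 | 1β-allyl-4α-methyl-2α,6α-bis(PMB-oxy)-3α-(TES-oxy)cyclohexan-5-one | C=CC[C@H]1[C@H](OCc2ccc(OC)cc2)[C@H](O[Si](CC)(CC)CC)[C@H](C)C(=O)[C@@H]1OCc2ccc(OC)cc2 | intermediate
20 | sodium C4=C5 enolate of 19 (not isolated) | C=CC[C@H]1[C@H](OCc2ccc(OC)cc2)[C@H](O[Si](CC)(CC)CC)C(C)=C([O-])[C@@H]1OCc2ccc(OC)cc2.[Na+] | intermediate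
21 | 1β-allyl-4β-hydroxy-4α-methyl-2α,6α-bis(PMB-oxy)-3α-(TES-oxy)cyclohexan-5-one | C=CC[C@H]1[C@H](OCc2ccc(OC)cc2)[C@H](O[Si](CC)(CC)CC)[C@@](C)(O)C(=O)[C@@H]1OCc2ccc(OC)cc2 | intermediate
22 | 1β-(2,3-dihydroxypropyl) analogue of 21 (not isolated; carbinol mixture) | OCC(O)C[C@H]1[C@H](OCc2ccc(OC)cc2)[C@H](O[Si](CC)(CC)CC)[C@@](C)(O)C(=O)[C@@H]1OCc2ccc(OC)cc2 | intermediate
23 | 1β-(2-oxoethyl) analogue of 21 | O=CC[C@H]1[C@H](OCc2ccc(OC)cc2)[C@H](O[Si](CC)(CC)CC)[C@@](C)(O)C(=O)[C@@H]1OCc2ccc(OC)cc2 | intermediate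
24 | 1β-[1-(dimethylamino)-3-oxopropan-2-yl] analogue of 21 (not isolated) | O=CC(CN(C)C)[C@H]1[C@H](OCc2ccc(OC)cc2)[C@H](O[Si](CC)(CC)CC)[C@@](C)(O)C(=O)[C@@H]1OCc2ccc(OC)cc2 | intermediate
25 | 1β-(3-oxoprop-1-en-2-yl) analogue of 21 | C=C(C=O)[C@H]1[C@H](OCc2ccc(OC)cc2)[C@H](O[Si](CC)(CC)CC)[C@@](C)(O)C(=O)[C@@H]1OCc2ccc(OC)cc2 | intermediate
26 | diisopinocampheylborinate of 27 at O8 (not isolated) | C=C([C@H]1[C@H](OCc2ccc(OC)cc2)[C@H](O[Si](CC)(CC)CC)[C@@](C)(O)C(=O)[C@@H]1OCc2ccc(OC)cc2)[C@H](CC=C)OB([C@@H]1C[C@@H]2C[C@H]([C@H]1C)C2(C)C)[C@@H]1C[C@@H]2C[C@H]([C@H]1C)C2(C)C | intermediate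
27 | 4β-hydroxy-1β-[(3S)-3-hydroxyhexa-1,5-dien-2-yl]-4α-methyl-2α,6α-bis(PMB-oxy)-3α-(TES-oxy)cyclohexan-5-one | C=C([C@H]1[C@H](OCc2ccc(OC)cc2)[C@H](O[Si](CC)(CC)CC)[C@@](C)(O)C(=O)[C@@H]1OCc2ccc(OC)cc2)[C@H](CC=C)O | intermediate
28 | 2-methylbut-2-ene | CC=C(C)C | starting material
29 | 4β-hydroxy-1β-[(3S)-3-hydroxy-6-methylhepta-1,5-dien-2-yl]-4α-methyl-2α,6α-bis(PMB-oxy)-3α-(TES-oxy)cyclohexan-5-one | C=C([C@H]1[C@H](OCc2ccc(OC)cc2)[C@H](O[Si](CC)(CC)CC)[C@@](C)(O)C(=O)[C@@H]1OCc2ccc(OC)cc2)[C@H](CC=C(C)C)O | intermediate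
30 | 2α,4β,6α-trihydroxy-1β-[(3S)-3-hydroxy-6-methylhepta-1,5-dien-2-yl]-4α-methyl-3α-(TES-oxy)cyclohexan-5-one | C=C([C@H]1[C@H](O)[C@H](O[Si](CC)(CC)CC)[C@@](C)(O)C(=O)[C@@H]1O)[C@H](CC=C(C)C)O | intermediate
31 | angelic acid | C/C=C(/C)C(=O)O | starting material
32 | 2α,6α,8-tris-O-angeloyl derivative of 30 | C=C([C@H]1[C@H](OC(=O)/C(C)=C\C)[C@H](O[Si](CC)(CC)CC)[C@@](C)(O)C(=O)[C@@H]1OC(=O)/C(C)=C\C)[C@H](CC=C(C)C)OC(=O)/C(C)=C\C | intermediate
33 | (10R)-10,11-epoxide of 32 (3-O-TES ether of the target) | C=C([C@H]1[C@H](OC(=O)/C(C)=C\C)[C@H](O[Si](CC)(CC)CC)[C@@](C)(O)C(=O)[C@@H]1OC(=O)/C(C)=C\C)[C@H](C[C@H]1OC1(C)C)OC(=O)/C(C)=C\C | intermediate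
34 | CNP0313777.1 | C=C([C@H]1[C@H](OC(=O)/C(C)=C\C)[C@H](O)[C@@](C)(O)C(=O)[C@@H]1OC(=O)/C(C)=C\C)[C@H](C[C@H]1OC1(C)C)OC(=O)/C(C)=C\C | target

**Step count**
Total: 22 steps. Longest linear sequence: 22 steps, from 1 to 34.

**Three steps most likely to fail**

Step 12. The oxymercuration of the trisubstituted, C-branched enol ether may be slow enough for the allyl alkene or the anisyl rings to be mercurated, the ketol may lose water to the enone, or the aldol may close with poor facial selectivity. Fallback: starting from 15, mild acid hydrolysis (AcOH/H2O/THF, rt) would open the enol ether and the anomeric acetal to the open-chain 3-allyl-2,4-bis(PMB-oxy)-5-oxoheptanal F1. The ring would then be closed without mercury as the dibutylboron enolate of the ethyl ketone (Bu2BOTf, i-Pr2NEt, CH2Cl2, −78 °C; pH 7 buffer/MeOH/H2O2 work-up). Enolisation should occur away from the α-alkoxy carbon, and the boron-bridged 6-(enolexo)-exo-trig transition state mirrors the mercury-bridged one, so the route would be rejoined at 18.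

Step 14. Deprotonation may occur at C6 instead of C4, or the C4 enolate may expel the axial silyloxy group at C3. Fallback: starting from 18, mesylation and in situ elimination (MsCl, Et3N, CH2Cl2, 0 °C) would pass through the 3α-mesylate F2 to 1β-allyl-4-methyl-2α,6α-bis(PMB-oxy)cyclohex-3-en-5-one F3. Alkaline hydrogen peroxide (H2O2, NaOH, MeOH, 0 °C) should epoxidise this enone anti to the C2 ether to give the 3β,4β-epoxy ketone F4. Dilute HClO4 in THF/H2O should open it trans-diaxially by attack of water at C3, the carbon remote from the carbonyl, to give the 3α,4β-dihydroxy ketone F5. Et3SiCl/imidazole should silylate only the secondary 3α-hydroxyl, and the route is rejoined at 21.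

Step 20. The angelates may isomerise to tiglates during activation or at 80 °C, acylation of the hindered C2 and C6 hydroxyls may stall, or the α-ketol may isomerise under warm amine base. Fallback: starting from 30, the three hydroxyls would be esterified with 2-(diphenoxyphosphoryl)propanoic acid (EDC·HCl, DMAP, CH2Cl2) to give the tris[2-(diphenoxyphosphoryl)propanoate] F6. The Z-trisubstituted alkenes would then be built on the molecule by an Ando-type Horner–Wadsworth–Emmons reaction with acetaldehyde (NaI, DBU, THF, −78 to 0 °C), coming back to the route at 32.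

**Further compounds**
F1 | step 12 | 3-allyl-2,4-bis(PMB-oxy)-5-oxoheptanal (C2–C4 as in 15) | O=C[C@@H](OCc1ccc(OC)cc1)[C@H](CC=C)[C@@H](OCc1ccc(OC)cc1)C(=O)CC
F2 | step 14 | 3α-methanesulfonate of 18 | C=CC[C@H]1[C@H](OCc2ccc(OC)cc2)[C@H](OS(C)(=O)=O)[C@H](C)C(=O)[C@@H]1OCc2ccc(OC)cc2
F3 | step 14 | 1β-allyl-4-methyl-2α,6α-bis(PMB-oxy)cyclohex-3-en-5-one | C=CC[C@H]1[C@H](OCc2ccc(OC)cc2)C=C(C)C(=O)[C@@H]1OCc2ccc(OC)cc2
F4 | step 14 | 1β-allyl-3β,4β-epoxy-4α-methyl-2α,6α-bis(PMB-oxy)cyclohexan-5-one | C=CC[C@H]1[C@H](OCc2ccc(OC)cc2)[C@H]3O[C@@]3(C)C(=O)[C@@H]1OCc2ccc(OC)cc2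
F5 | step 14 | 1β-allyl-3α,4β-dihydroxy-4α-methyl-2α,6α-bis(PMB-oxy)cyclohexan-5-one | C=CC[C@H]1[C@H](OCc2ccc(OC)cc2)[C@H](O)[C@@](C)(O)C(=O)[C@@H]1OCc2ccc(OC)cc2
F6 | step 20 | 2α,6α,8-tris-O-[2-(diphenoxyphosphoryl)propanoyl] derivative of 30 | C=C([C@H]1[C@H](OC(=O)C(C)P(=O)(Oc2ccccc2)Oc2ccccc2)[C@H](O[Si](CC)(CC)CC)[C@@](C)(O)C(=O)[C@@H]1OC(=O)C(C)P(=O)(Oc2ccccc2)Oc2ccccc2)[C@H](CC=C(C)C)OC(=O)C(C)P(=O)(Oc2ccccc2)Oc2ccccc2
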